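Numbering the ten-membered ring from the carbon bearing the 3-acetoxyprop-1-en-2-yl group (C1) through the isovalerate carbon (C3), the alkene (C4=C5), two methylenes (C6, C7) and the epoxide (C8–C9) to C10, and reading the epoxide as a masked C8=C9 alkene, the ring is a cyclodeca-1,5-diene with C6–C7 as the σ-bond of a Cope retron. The key step is an anionic oxy-Cope rearrangement of a trans-1,2-dialkenylcyclohexanol (ring C4–C3–C2–C1–C10–C9, from (+)-nopinone). It forms C6–C7, cleaves C4–C9, expands six to ten atoms and sets both ring-trans alkenes. The enolate is trapped as the C4 enol triflate, later converted into the C4 hydroxymethyl group.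

Key step: step 9

Remark on stereochemistry: C3 is carried with the configuration opposite to the target (all-cis cyclohexane series, needed for the trans-dialkenyl carbinol) and is inverted in step 17. "Ring-trans" describes the endocyclic alkenes of the ten-membered intermediates whatever their CIP label.
Assumption: compounds 1, 3 and 16 and the reagents named under the conditions (including (tributylstannyl)methanol) are purchased.

Step 1
Reactants: 1 (1R,5S)-(+)-nopinone
Product: 2 (S)-4-(prop-1-en-2-yl)cyclohex-1-en-1-yl acetate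
Conditions: Ac2O, BF3·OEt2, Zn(OAc)2, 0 °C to rt
Reagents that add atoms: acetic anhydride, CC(=O)OC(C)=O
Why: Lewis-acid-promoted cyclobutane fragmentation of nopinone (the acylated carbonyl triggers cleavage of the bridgehead–CMe2 bond and the tertiary cation loses a proton to the isopropenyl group) should give the enol acetate regiospecifically on the former bridgehead side, the untouched ring stereocentre becoming C1 of the target.

Step 2
Reactants: 3 2-bromoprop-2-en-1-ol
Product: 4 [(2-bromoprop-2-en-1-yl)oxy](tert-butyl)dimethylsilane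
Conditions: TBSCl, imidazole, CH2Cl2, 0 °C to rt
Reagents that add atoms: tert-butyldimethylsilyl chloride, CC(C)(C)[Si](C)(C)Cl
Why: Standard silylation of a primary alcohol.

Step 3
Reactants: 2 (S)-4-(prop-1-en-2-yl)cyclohex-1-en-1-yl acetate; 4 [(2-bromoprop-2-en-1-yl)oxy](tert-butyl)dimethylsilane
Product: 6 (2R,4S)-2-{3-[(tert-butyldimethylsilyl)oxy]prop-1-en-2-yl}-4-(prop-1-en-2-yl)cyclohexan-1-one, via tributyltin enolate 5 (not isolated)
Conditions: Bu3SnOMe, PdCl2[P(o-tol)3]2 (cat.), toluene, 100 °C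
Reagents that add atoms: none
Why: Migita–Kosugi α-alkenylation, in which the enol acetate gives the tin enolate regiospecifically and this couples with the vinyl bromide by oxidative addition, transmetalation and reductive elimination; the epimerisable α-centre is expected to settle equatorial, cis to the C4 substituent.

Step 4
Reactants: 6 (2R,4S)-2-{3-[(tert-butyldimethylsilyl)oxy]prop-1-en-2-yl}-4-(prop-1-en-2-yl)cyclohexan-1-one
Product: 7 (2R,4S)-2-{3-[(tert-butyldimethylsilyl)oxy]prop-1-en-2-yl}-4-(3-chloroprop-1-en-2-yl)cyclohexan-1-one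
Conditions: Ca(OCl)2, CO2 (dry ice), CH2Cl2/H2O, 0 °C
Reagents that add atoms: calcium hypochlorite, [Ca+2].[O-]Cl.[O-]Cl
Why: Ene-type allylic chlorination with hypochlorous acid should occur at the more nucleophilic 1,1-dialkyl alkene, the other 1,1-disubstituted alkene being deactivated by its allylic silyloxy and acyl groups.

Step 5
Reactants: 7 (2R,4S)-2-{3-[(tert-butyldimethylsilyl)oxy]prop-1-en-2-yl}-4-(3-chloroprop-1-en-2-yl)cyclohexan-1-one
Product: 8 2-[(1S,3R)-3-{3-[(tert-butyldimethylsilyl)oxy]prop-1-en-2-yl}-4-oxocyclohexyl]prop-2-en-1-yl acetate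
Conditions: Bu4NOAc, acetone, rt
Reagents that add atoms: tetrabutylammonium acetate, CC(=O)[O-].CCCC[N+](CCCC)(CCCC)CCCC
Why: SN2 displacement of the primary allylic chloride by acetate (SN2′ attack gives the same product because the allyl unit is symmetric about its central carbon).

Step 6
Reactants: 8 2-[(1S,3R)-3-{3-[(tert-butyldimethylsilyl)oxy]prop-1-en-2-yl}-4-oxocyclohexyl]prop-2-en-1-yl acetate
Product: 10 2-[(1R,3R,5R)-3-hydroxy-4-oxo-5-{3-[(tert-butyldimethylsilyl)oxy]prop-1-en-2-yl}cyclohexyl]prop-2-en-1-yl acetate (all-cis), via anilinooxy ketone 9 (not isolated)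
Conditions: L-proline (cat.), PhNO, DMSO, rt; then CuSO4·5H2O (cat.), MeOH, 0 °C
Reagents that add atoms: nitrosobenzene, O=Nc1ccccc1
Why: Proline-catalysed α-aminoxylation, in which the enamine forms on the unsubstituted α-methylene and the carboxylic acid of L-proline directs O-attack of nitrosobenzene to the face giving the (R)-carbinol (equatorial, cis to both ring substituents, catalyst control), followed by Cu(II)-mediated N–O cleavage.

Step 7
Reactants: 10 2-[(1R,3R,5R)-3-hydroxy-4-oxo-5-{3-[(tert-butyldimethylsilyl)oxy]prop-1-en-2-yl}cyclohexyl]prop-2-en-1-yl acetate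
Product: 11 (1S,2R,4R,6R)-1-ethenyl-4-(3-hydroxyprop-1-en-2-yl)-6-{3-[(tert-butyldimethylsilyl)oxy]prop-1-en-2-yl}cyclohexane-1,2-diol
Conditions: vinylMgBr (excess), THF, −78 to 0 °C
Reagents that add atoms: vinylmagnesium bromide, C=C[Mg]Br
Why: Grignard 1,2-addition to the α-alkoxide-chelated ketone with both α-substituents equatorial should proceed by equatorial attack, giving the axial tertiary alcohol with vinyl trans to the neighbouring alkenyl group (cis-diol); the excess reagent also cleaves the acetate.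

Step 8
Reactants: 11 (1S,2R,4R,6R)-1-ethenyl-4-(3-hydroxyprop-1-en-2-yl)-6-{3-[(tert-butyldimethylsilyl)oxy]prop-1-en-2-yl}cyclohexane-1,2-diol
Product: 12 (1S,2R,4R,6R)-1-ethenyl-2-[(triethylsilyl)oxy]-4-{3-[(triethylsilyl)oxy]prop-1-en-2-yl}-6-{3-[(tert-butyldimethylsilyl)oxy]prop-1-en-2-yl}cyclohexan-1-ol
Conditions: TESCl, imidazole, DMF, 0 °C
Reagents that add atoms: chlorotriethylsilane, CC[Si](Cl)(CC)CC
Why: Silylation of the primary and secondary hydroxyls; the hindered axial tertiary alcohol should not react.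

Step 9
Reactants: 12 (1S,2R,4R,6R)-1-ethenyl-2-[(triethylsilyl)oxy]-4-{3-[(triethylsilyl)oxy]prop-1-en-2-yl}-6-{3-[(tert-butyldimethylsilyl)oxy]prop-1-en-2-yl}cyclohexan-1-ol
Product: 14 (1R,3R)-ten-membered enol triflate (C4–OTf; C4=C5 and C8=C9 both ring-trans; CIP 4Z,8Z; TES ethers at C3–O and on the C1 side chain; TBS ether on the C8 CH2O), via potassium enolate 13 (not isolated)
Conditions: KH, 18-crown-6, THF, 0 °C to rt; then PhNTf2, −78 to 0 °C
Reagents that add atoms: N-phenylbis(trifluoromethanesulfonimide), O=S(=O)(N(c1ccccc1)S(=O)(=O)C(F)(F)F)C(F)(F)F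
Why: Deprotonation gives the potassium alkoxide, whose [3,3]-sigmatropic (anionic oxy-Cope) rearrangement forms the C6–C7 bond between the two terminal vinyl carbons and breaks the C4–C9 ring bond, and the resulting enolate 13 is O-sulfonylated in the same flask. The closest known reaction type is the anionic oxy-Cope ring expansion of trans-1,2-divinylcyclohexanols to (E)-cyclodec-5-enones used for germacrane skeletons, followed by ordinary enolate triflation. The ten-membered ring is closed by a concerted ring expansion (six to ten) through a chair-like six-centre transition state embedded in the cyclohexane chair, not by end-to-end macrocyclisation. No stereocentre is created (C1 and C3 are carried over), and the geometry of both new π-bonds is fixed by a transition state in which the vinyl group, the 2-substituted alkenyl group, the C3 silyloxy group and the C1 side chain are all equatorial and O− is axial, so that C3/C6 and C7/C10 end up trans. The step needs this ring-trans,trans geometry, which the trans-diequatorial alkenyl groups from step 7 secure, and trapping of the C4=C5 enolate, which is born regiospecifically, is quenched cold before proton transfer and cannot eliminate the α′ C3 oxygen. Reversible 1,2-silyl migration to the alkoxide, if it occurs, should be funnelled to product by the irreversible rearrangement.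

Step 10
Reactants: 14 (1R,3R)-ten-membered enol triflate
Product: 15 (1R,3R)-C4-hydroxymethyl diene (CIP 4E,8Z; silyl ethers as in 14)
Conditions: Bu3SnCH2OH, Pd(PPh3)4 (cat.), LiCl, THF, 60 °C
Reagents that add atoms: (tributylstannyl)methanol, CCCC[Sn](CCCC)(CCCC)CO
Why: Stille coupling of the enol triflate with the hydroxymethylstannane should proceed with retention of alkene geometry and leave the C4 hydroxymethyl group as the only free hydroxyl.

Step 11
Reactants: 16 (R)-4-benzyl-3-propanoyl-1,3-oxazolidin-2-one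
Product: 18 (R)-4-benzyl-3-[(2R,3S)-3-hydroxy-2-methylbutanoyl]-1,3-oxazolidin-2-one, via dibutylboron enolate 17 (not isolated)
Conditions: Bu2BOTf, iPr2NEt, CH2Cl2, 0 °C; MeCHO, −78 to 0 °C; then pH 7 buffer, MeOH, H2O2
Reagents that add atoms: acetaldehyde, CC=O
Why: Evans syn-aldol through the (Z)-boron enolate and a Zimmerman–Traxler transition state, the (R)-benzyl auxiliary giving the (2R,3S) adduct.

Step 12
Reactants: 18 (R)-4-benzyl-3-[(2R,3S)-3-hydroxy-2-methylbutanoyl]-1,3-oxazolidin-2-one
Product: 19 (R)-4-benzyl-3-{(2R,3S)-3-[(tert-butyldimethylsilyl)oxy]-2-methylbutanoyl}-1,3-oxazolidin-2-one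
Conditions: TBSOTf, 2,6-lutidine, CH2Cl2, 0 °C
Reagents that add atoms: tert-butyldimethylsilyl triflate, CC(C)(C)[Si](C)(C)OS(=O)(=O)C(F)(F)F
Why: Silylation of the secondary alcohol under non-epimerising conditions.

Step 13
Reactants: 19 (R)-4-benzyl-3-{(2R,3S)-3-[(tert-butyldimethylsilyl)oxy]-2-methylbutanoyl}-1,3-oxazolidin-2-one
Product: 21 (2R,3S)-3-[(tert-butyldimethylsilyl)oxy]-2-methylbutanoic acid, via peroxy acid 20 (not isolated)
Conditions: LiOH, H2O2, THF/H2O, 0 °C; Na2SO3; then HCl to pH 3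
Reagents that add atoms: hydrogen peroxide, OO
Why: Hydroperoxide cleaves the exocyclic imide carbonyl selectively and sulfite reduces the peracid, without epimerisation of the α-centre.

Step 14
Reactants: 15 (1R,3R)-C4-hydroxymethyl diene; 21 (2R,3S)-3-[(tert-butyldimethylsilyl)oxy]-2-methylbutanoic acid
Product: 22 (1R,3R)-C4-CH2 ester of 15 with acid 21
Conditions: EDC·HCl, DMAP, CH2Cl2, 0 °C to rt
Reagents that add atoms: none
Why: Carbodiimide (Steglich) esterification of the only free, primary allylic hydroxyl.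

Step 15
Reactants: 22 (1R,3R)-C4-CH2 ester
Product: 23 (1R,3R)-diol (free C3–OH and free side-chain CH2OH on C1; both TBS ethers retained)
Conditions: HF·pyridine, pyridine, THF, 0 °C
Reagents that add atoms: none
Why: Buffered HF·pyridine should remove the two triethylsilyl ethers much faster than the tert-butyldimethylsilyl ethers.

Step 16
Reactants: 23 (1R,3R)-diol
Product: 24 (1R,3R)-monoacetate (acetate on the C1 side-chain CH2O; free C3–OH)
Conditions: AcCl, 2,4,6-collidine, CH2Cl2, −78 °C
Reagents that add atoms: acetyl chloride, CC(Cl)=O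
Why: Acetyl chloride/collidine at low temperature acylates the primary allylic alcohol selectively over the hindered secondary one.

Step 17
Reactants: 24 (1R,3R)-monoacetate
Product: 25 (1R,3S)-C3 isovalerate (both TBS ethers retained)
Conditions: isovaleric acid, PPh3, DIAD, toluene, 0 °C to rt
Reagents that add atoms: 3-methylbutanoic acid, CC(C)CC(=O)O
Why: Mitsunobu esterification, in which SN2 displacement of the C3 oxyphosphonium by isovalerate inverts C3 to the (S) configuration of the target and installs the ester in one operation.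

Step 18
Reactants: 25 (1R,3S)-C3 isovalerate
Product: 26 (1R,3S)-diol (free C8–CH2OH and free side-chain secondary OH)
Conditions: HF·pyridine, pyridine, THF, 0 °C to rt
Reagents that add atoms: none
Why: Fluoride cleavage of both TBS ethers is done before the acid- and HF-sensitive epoxide exists.

Step 19
Reactants: 26 (1R,3S)-diol
Product: 27 CNP0132467.1 (target; 1S,3S,8S,9R in the ring numbering above; side chain 2R,3S)
Conditions: Ti(OiPr)4, L-(+)-diethyl tartrate (stoichiometric), t-BuOOH, 4 Å MS, CH2Cl2, −20 °C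
Reagents that add atoms: tert-butyl hydroperoxide, CC(C)(C)OO
Why: Sharpless asymmetric epoxidation, in which only the allylic-alcohol alkene C8=C9 is epoxidised and L-(+)-tartrate should deliver oxygen to the face giving (8S,9R) by reagent control, the trans-cyclodecene unit being free to present either face by ring flipping.

Compound list
1 | (1R,5S)-(+)-nopinone | O=C1CC[C@H]2C[C@@H]1C2(C)C | starting material
2 | (S)-4-(prop-1-en-2-yl)cyclohex-1-en-1-yl acetate | CC(=O)OC1=CC[C@@H](C(C)=C)CC1 | intermediate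
3 | 2-bromoprop-2-en-1-ol | C=C(Br)CO | starting material
4 | [(2-bromoprop-2-en-1-yl)oxy](tert-butyl)dimethylsilane | C=C(Br)CO[Si](C)(C)C(C)(C)C | intermediate
5 | tributyltin enolate of (S)-4-(prop-1-en-2-yl)cyclohexanone (not isolated) | CCCC[Sn](CCCC)(CCCC)OC1=CC[C@@H](C(C)=C)CC1 | intermediate
6 | (2R,4S)-2-{3-[(tert-butyldimethylsilyl)oxy]prop-1-en-2-yl}-4-(prop-1-en-2-yl)cyclohexan-1-one (2,4-cis) | O=C1CC[C@H](C(C)=C)C[C@@H]1C(=C)CO[Si](C)(C)C(C)(C)C | intermediate
7 | (2R,4S)-2-{3-[(tert-butyldimethylsilyl)oxy]prop-1-en-2-yl}-4-(3-chloroprop-1-en-2-yl)cyclohexan-1-one | O=C1CC[C@H](C(=C)CCl)C[C@@H]1C(=C)CO[Si](C)(C)C(C)(C)C | intermediate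
8 | 2-[(1S,3R)-3-{3-[(tert-butyldimethylsilyl)oxy]prop-1-en-2-yl}-4-oxocyclohexyl]prop-2-en-1-yl acetate | O=C1CC[C@H](C(=C)COC(C)=O)C[C@@H]1C(=C)CO[Si](C)(C)C(C)(C)C | intermediate
9 | 2-[(1R,3R,5R)-3-(anilinooxy)-4-oxo-5-{3-[(tert-butyldimethylsilyl)oxy]prop-1-en-2-yl}cyclohexyl]prop-2-en-1-yl acetate (not isolated) | O=C1[C@H](ONc2ccccc2)C[C@H](C(=C)COC(C)=O)C[C@@H]1C(=C)CO[Si](C)(C)C(C)(C)C | intermediate
10 | 2-[(1R,3R,5R)-3-hydroxy-4-oxo-5-{3-[(tert-butyldimethylsilyl)oxy]prop-1-en-2-yl}cyclohexyl]prop-2-en-1-yl acetate (all-cis) | O=C1[C@H](O)C[C@H](C(=C)COC(C)=O)C[C@@H]1C(=C)CO[Si](C)(C)C(C)(C)C | intermediate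
11 | (1S,2R,4R,6R)-1-ethenyl-4-(3-hydroxyprop-1-en-2-yl)-6-{3-[(tert-butyldimethylsilyl)oxy]prop-1-en-2-yl}cyclohexane-1,2-diol | C=C[C@@]1(O)[C@H](O)C[C@H](C(=C)CO)C[C@@H]1C(=C)CO[Si](C)(C)C(C)(C)C | intermediate
12 | (1S,2R,4R,6R)-1-ethenyl-2-[(triethylsilyl)oxy]-4-{3-[(triethylsilyl)oxy]prop-1-en-2-yl}-6-{3-[(tert-butyldimethylsilyl)oxy]prop-1-en-2-yl}cyclohexan-1-ol | C=C[C@@]1(O)[C@H](O[Si](CC)(CC)CC)C[C@H](C(=C)CO[Si](CC)(CC)CC)C[C@@H]1C(=C)CO[Si](C)(C)C(C)(C)C | intermediate
13 | potassium enolate of the (1R,3R)-ring-expanded cyclodeca-4,8-dienone, C4(O−)=C5 and C8=C9 ring-trans (not isolated) | C=C(CO[Si](CC)(CC)CC)[C@H]1C[C@@H](O[Si](CC)(CC)CC)/C([O-])=C/CC/C(CO[Si](C)(C)C(C)(C)C)=C/C1.[K+] | intermediate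
14 | (1R,3R)-8-{[(tert-butyldimethylsilyl)oxy]methyl}-3-[(triethylsilyl)oxy]-1-{3-[(triethylsilyl)oxy]prop-1-en-2-yl}cyclodeca-4,8-dien-4-yl triflate (overview numbering; both alkenes ring-trans, CIP 4Z,8Z) | C=C(CO[Si](CC)(CC)CC)[C@H]1C[C@@H](O[Si](CC)(CC)CC)/C(OS(=O)(=O)C(F)(F)F)=C/CC/C(CO[Si](C)(C)C(C)(C)C)=C/C1 | intermediate
15 | [(1R,3R)-8-{[(tert-butyldimethylsilyl)oxy]methyl}-3-[(triethylsilyl)oxy]-1-{3-[(triethylsilyl)oxy]prop-1-en-2-yl}cyclodeca-4,8-dien-4-yl]methanol (ring-trans, CIP 4E,8Z) | C=C(CO[Si](CC)(CC)CC)[C@H]1C[C@@H](O[Si](CC)(CC)CC)/C(CO)=C/CC/C(CO[Si](C)(C)C(C)(C)C)=C/C1 | intermediate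
16 | (R)-4-benzyl-3-propanoyl-1,3-oxazolidin-2-one | O=C1OC[C@@H](Cc2ccccc2)N1C(=O)CC | starting material
17 | (Z)-dibutylboron enolate of 16 (not isolated) | CCCCB(CCCC)O/C(=C\C)N1[C@H](Cc2ccccc2)COC1=O | intermediate
18 | (R)-4-benzyl-3-[(2R,3S)-3-hydroxy-2-methylbutanoyl]-1,3-oxazolidin-2-one | O=C1OC[C@@H](Cc2ccccc2)N1C(=O)[C@H](C)[C@H](C)O | intermediate
19 | (R)-4-benzyl-3-{(2R,3S)-3-[(tert-butyldimethylsilyl)oxy]-2-methylbutanoyl}-1,3-oxazolidin-2-one | O=C1OC[C@@H](Cc2ccccc2)N1C(=O)[C@H](C)[C@H](C)O[Si](C)(C)C(C)(C)C | intermediate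
20 | (2R,3S)-3-[(tert-butyldimethylsilyl)oxy]-2-methylbutaneperoxoic acid (not isolated) | OOC(=O)[C@H](C)[C@H](C)O[Si](C)(C)C(C)(C)C | intermediate
21 | (2R,3S)-3-[(tert-butyldimethylsilyl)oxy]-2-methylbutanoic acid | OC(=O)[C@H](C)[C@H](C)O[Si](C)(C)C(C)(C)C | intermediate
22 | ester of 15 (C4–CH2O) with acid 21, (1R,3R), silyl ethers retained | C=C(CO[Si](CC)(CC)CC)[C@H]1C[C@@H](O[Si](CC)(CC)CC)/C(COC(=O)[C@H](C)[C@H](C)O[Si](C)(C)C(C)(C)C)=C/CC/C(CO[Si](C)(C)C(C)(C)C)=C/C1 | intermediate
23 | (1R,3R)-diol: free C3–OH and free CH2OH on the C1 side chain, TBS ethers at C8–CH2O and on the ester side chain | C=C(CO)[C@H]1C[C@@H](O)/C(COC(=O)[C@H](C)[C@H](C)O[Si](C)(C)C(C)(C)C)=C/CC/C(CO[Si](C)(C)C(C)(C)C)=C/C1 | intermediate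
24 | (1R,3R)-monoacetate: 3-acetoxyprop-1-en-2-yl group at C1, free C3–OH | C=C(COC(C)=O)[C@H]1C[C@@H](O)/C(COC(=O)[C@H](C)[C@H](C)O[Si](C)(C)C(C)(C)C)=C/CC/C(CO[Si](C)(C)C(C)(C)C)=C/C1 | intermediate
25 | (1R,3S)-C3 isovalerate, bis-TBS ether | C=C(COC(C)=O)[C@H]1C[C@H](OC(=O)CC(C)C)/C(COC(=O)[C@H](C)[C@H](C)O[Si](C)(C)C(C)(C)C)=C/CC/C(CO[Si](C)(C)C(C)(C)C)=C/C1 | intermediate
26 | (1R,3S)-diol: free C8–CH2OH and free (3S)-hydroxyl of the butanoate | C=C(COC(C)=O)[C@H]1C[C@H](OC(=O)CC(C)C)/C(COC(=O)[C@H](C)[C@H](C)O)=C/CC/C(CO)=C/C1 | intermediate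
27 | CNP0132467.1 | C=C(COC(C)=O)[C@H]1C[C@H](OC(=O)CC(C)C)/C(COC(=O)[C@H](C)[C@H](C)O)=C/CC[C@@]2(CO)O[C@@H]2C1 | target

Total step count: 19. Longest linear sequence: 15 steps (1, 3–10, 14–19).

Steps most likely to fail

Step 9. The C3 triethylsilyl group may migrate to the neighbouring potassium alkoxide and stall the rearrangement, or the enolate may lose its regio- or geometric integrity by proton transfer before O-sulfonylation. Fallback: starting from 12, the rearrangement is run as before but quenched at −78 °C with TMSCl/Et3N, so that the neutral trimethylsilyl enol ether F1 is isolated and purified. The lithium enolate is then regenerated regio- and stereospecifically with MeLi (THF, 0 °C) and sulfonylated with N-(5-chloro-2-pyridyl)triflimide, which returns to 14.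

Step 17. SN2′ attack at C5, elimination to a diene, or no reaction at the hindered macrocyclic allylic carbinol may compete with clean inversion. Fallback: starting from 24, Dess–Martin oxidation (NaHCO3-buffered) gives the C3 enone F2. Reagent-controlled CBS reduction (oxazaborolidine enantiomer chosen by the large-alkenyl/small-methylene model, catecholborane, −78 °C) gives the (3S)-allylic alcohol F3. Acylation with isovaleric anhydride/DMAP returns to 25.

Step 19. Facial selectivity may be poor if the ring conformer exposing the required face of C8=C9 is disfavoured, and titanium may cause transesterification of the ester-rich diol. Fallback: starting from 25, a non-directed Shi epoxidation (fructose-derived ketone of the enantiomeric series assigned by the spiro transition-state model, Oxone, buffered MeCN/dimethoxymethane–water, 0 °C) should epoxidise the most electron-rich trisubstituted alkene C8=C9 to give the bis-TBS epoxide F4. Desilylation with AcOH-buffered TBAF (not HF·pyridine, which would open the epoxide) then gives 27.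

Further compounds
F1 | step 9 | trimethylsilyl enol ether of the (1R,3R)-ring-expanded ketone (C4–OSiMe3, ring-trans alkenes) | C=C(CO[Si](CC)(CC)CC)[C@H]1C[C@@H](O[Si](CC)(CC)CC)/C(O[Si](C)(C)C)=C/CC/C(CO[Si](C)(C)C(C)(C)C)=C/C1
F2 | step 17 | C3 ketone (enone) derived from 24 | C=C(COC(C)=O)[C@H]1CC(=O)/C(COC(=O)[C@H](C)[C@H](C)O[Si](C)(C)C(C)(C)C)=C/CC/C(CO[Si](C)(C)C(C)(C)C)=C/C1
F3 | step 17 | (1R,3S)-allylic alcohol, C3 epimer of 24 | C=C(COC(C)=O)[C@H]1C[C@H](O)/C(COC(=O)[C@H](C)[C@H](C)O[Si](C)(C)C(C)(C)C)=C/CC/C(CO[Si](C)(C)C(C)(C)C)=C/C1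
F4 | step 19 | bis-TBS ether of the target epoxide | C=C(COC(C)=O)[C@H]1C[C@H](OC(=O)CC(C)C)/C(COC(=O)[C@H](C)[C@H](C)O[Si](C)(C)C(C)(C)C)=C/CC[C@@]2(CO[Si](C)(C)C(C)(C)C)O[C@@H]2C1
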